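The C7 quaternary carbon and the C6 bromide of the cyclohexene lie α and β to C2, so the pair is read as the product of a bromonium-triggered semipinacol shift, and the ring itself is bought as 2-methylcyclohexenone. One catalyst-set carbinol (C2 of a 1-(but-2-ynyl)-2-methylcyclohex-2-en-1-ol) is traded in a single operation for both ring stereocentres and the C7–C8 bond. The alkyne survives NBS and is then grown into the geranyl chain. One Shi bis-epoxidation sets C9, C10 and C13, and bromide opening of the bis-epoxide lets the C14 alkoxide close the 15-membered lactone.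

Key step: step 3

Remark (locants): C1 is the benzylic CH2; C2–C7 are the cyclohexene carbons (C2 bears C1, C3 its methyl, C6 the bromine, C7 the quaternary methyl carbon); C8–C14 is the chain (C9–C10 epoxide, C13 bromide, C14 the gem-dimethyl carbon bearing the ester oxygen). The target is (6S,7S,9S,10S,13R).
Remark (assumption): in step 1 the ligand antipode is taken to be the one that gives the (S)-carbinol.

Step 1
Reactants: 1 2-methylcyclohex-2-en-1-one; 2 allenylboronic acid pinacol ester
Product: 3 (1S)-2-methyl-1-(prop-2-yn-1-yl)cyclohex-2-en-1-ol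
Conditions: CuOAc (5 mol %), chiral bisphosphine [(R,R)-Ph-BPE or its antipode, 6 mol %], LiOt-Bu (10 mol %), i-PrOH (1.2 equiv), THF, −40 °C
Reagents that add atoms: none
Why: Cu(I)-catalysed enantioselective propargylation of a ketone, in which B-to-Cu exchange gives an allenylcopper that adds 1,2 to the carbonyl through a cyclic SE2' transition state, the ligand choosing the carbonyl face between the sp2 C(CH3)= arm and the sp3 CH2 arm and so setting C2 as (S).

Step 2
Reactants: 3 (1S)-2-methyl-1-(prop-2-yn-1-yl)cyclohex-2-en-1-ol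
Product: 4 (1S)-1-(but-2-yn-1-yl)-2-methylcyclohex-2-en-1-ol
Conditions: n-BuLi (2.1 equiv), THF, −78 → −20 °C; MeI (1.2 equiv), −78 °C → rt
Reagents that add atoms: iodomethane, CI
Why: C-methylation of the lithium acetylide of the alkoxide–acetylide dianion, the hindered lithium tertiary alkoxide not being alkylated in THF and the stereocentre not being touched.

Step 3
Reactants: 4 (1S)-1-(but-2-yn-1-yl)-2-methylcyclohex-2-en-1-ol
Product: 5 (2S,3S)-3-bromo-2-(but-2-yn-1-yl)-2-methylcyclohexan-1-one
Conditions: NBS (1.1 equiv), CH2Cl2, −30 → 0 °C, dark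
Reagents that add atoms: N-bromosuccinimide, O=C1CCC(=O)N1Br
Why: NBS transfers Br+ reversibly to the C6=C7 alkene; the bromonium ion on the face opposite the but-2-ynyl group has the C2–C8 bond antiperiplanar to the breaking C7–Br bond (allylic 1,2-strain with the C7 methyl keeps the but-2-ynyl group, not the hydroxyl, pseudoaxial), and it collapses by a suprafacial 1,2-shift of C8 from C2 to C7 while the C2 hydroxyl becomes the ketone. The closest known reaction type is the halonium-induced semipinacol rearrangement of tertiary allylic alcohols to α-quaternary β-halo ketones, the halogen counterpart of the Lewis-acid semipinacol rearrangement of 2,3-epoxy alcohols. No ring is closed: the six-membered ring is that of 1. C7 (S) is controlled by the carbinol centre of 4, because C8 arrives on the ring face it left, and C6 (S) by the obligatory anti relationship between bromine and the migrating carbon, so that bromine ends trans to C8 and cis to the C7 methyl. The step needs chemoselectivity for the alkene over the alkyne, which is secured by carrying the chain as a but-2-ynyl group (alkynes react with bromonium donors far more slowly than trisubstituted alkenes, whereas a geranyl group would not survive), and exocyclic migration over ring contraction or bromo-epoxide formation, which is secured because the ring C2–C3 bond lies near the alkene plane and the hydroxyl is syn to bromine in the productive bromonium ion.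

Step 4
Reactants: 5 (2S,3S)-3-bromo-2-(but-2-yn-1-yl)-2-methylcyclohexan-1-one
Product: 6 (2S,3S)-3-bromo-2-(but-2-yn-1-yl)-2,6-dimethylcyclohexan-1-one (both C6 epimers)
Conditions: LDA (1.05 equiv), THF, −78 °C; MeI, −78 → −30 °C
Reagents that add atoms: iodomethane, CI
Why: Kinetic enolate alkylation at the only enolisable position (the other α-carbon is quaternary, so the β-bromide cannot leave by E1cB), either epimer of the new centre serving because it becomes sp2 in step 5.

Step 5
Reactants: 6 (2S,3S)-3-bromo-2-(but-2-yn-1-yl)-2,6-dimethylcyclohexan-1-one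
Product: 7 (5S,6S)-5-bromo-6-(but-2-yn-1-yl)-2,6-dimethylcyclohex-1-en-1-yl trifluoromethanesulfonate
Conditions: KHMDS (1.1 equiv), THF, −78 °C; PhNTf2, −78 → 0 °C
Reagents that add atoms: N-phenylbis(trifluoromethanesulfonimide), O=S(=O)(N(c1ccccc1)S(=O)(=O)C(F)(F)F)C(F)(F)F
Why: O-triflation of the only possible enolate gives the tetrasubstituted enol triflate regiospecifically, as with 2,2,6-trimethylcyclohexanone, and leaves C6 and C7 untouched.

Step 6
Reactants: 7 (5S,6S)-5-bromo-6-(but-2-yn-1-yl)-2,6-dimethylcyclohex-1-en-1-yl trifluoromethanesulfonate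
Product: 8 (5S,6S)-5-bromo-6-[(2E)-3-iodobut-2-en-1-yl]-2,6-dimethylcyclohex-1-en-1-yl trifluoromethanesulfonate
Conditions: Cp2Zr(H)Cl (1.5 equiv), THF, rt → 40 °C; I2, 0 °C
Reagents that add atoms: iodine, II
Why: syn-Hydrozirconation of the internal alkyne with the Schwartz reagent places zirconium on C10, beside the small methyl group and away from the branched C8 side (regio-equilibration by a slight excess of hydride), and iodinolysis with retention should give the E-iodide, the enol triflate and the alkyl bromide being inert.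

Step 7
Reactants: 8 (5S,6S)-5-bromo-6-[(2E)-3-iodobut-2-en-1-yl]-2,6-dimethylcyclohex-1-en-1-yl trifluoromethanesulfonate; 9 5-bromo-2-methylpent-2-ene
Product: 11 (5S,6S)-5-bromo-6-[(2E)-3,7-dimethylocta-2,6-dien-1-yl]-2,6-dimethylcyclohex-1-en-1-yl trifluoromethanesulfonate, via homoprenylzinc bromide 10 (not isolated)
Conditions: 9, Zn dust (I2 cat.), DMA, 70 °C; then 8, PdCl2(dppf) (5 mol %), THF, rt
Reagents that add atoms: none
Why: Negishi sp3–sp2 coupling with retention of alkene geometry, oxidative addition into the vinyl C–I bond being far faster than into the hindered tetrasubstituted enol triflate or the secondary C–Br bond.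

Step 8
Reactants: 11 (5S,6S)-5-bromo-6-[(2E)-3,7-dimethylocta-2,6-dien-1-yl]-2,6-dimethylcyclohex-1-en-1-yl trifluoromethanesulfonate
Product: 12 (5S,6S)-5-bromo-6-({(2S,3S)-3-[2-((2S)-3,3-dimethyloxiran-2-yl)ethyl]-3-methyloxiran-2-yl}methyl)-2,6-dimethylcyclohex-1-en-1-yl trifluoromethanesulfonate
Conditions: ent-Shi ketone (L-fructose-derived, 40 mol %), Oxone, K2CO3, Bu4NHSO4, MeCN–DMM–aq. borate/EDTA buffer (pH 10.5), 0 °C
Reagents that add atoms: potassium peroxymonosulfate (Oxone), [K+].[O-]S(=O)(=O)OO
Why: Shi asymmetric epoxidation (chiral dioxirane, spiro transition state) epoxidises both trisubstituted chain alkenes under catalyst control, the enantiomer of the usual catalyst giving (9S,10S) and (13S), while the electron-poor enol triflate alkene is not oxidised, which is why the ring alkene is still masked at this stage.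

Step 9
Reactants: 13 4-hydroxy-3-methylbenzoic acid
Product: 14 3-methyl-4-[(triisopropylsilyl)oxy]benzoic acid
Conditions: TIPSCl (2.3 equiv), imidazole, DMF, rt; then AcOH–THF–H2O, rt
Reagents that add atoms: chlorotriisopropylsilane, CC(C)[Si](Cl)(C(C)C)C(C)C
Why: Silylation of phenol and acid followed by selective hydrolysis of the labile silyl ester leaves the aryl silyl ether.

Step 10
Reactants: 14 3-methyl-4-[(triisopropylsilyl)oxy]benzoic acid
Product: 15 1,1,1,3,3,3-hexafluoropropan-2-yl 3-methyl-4-[(triisopropylsilyl)oxy]benzoate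
Conditions: (CF3)2CHOH (5 equiv), EDC·HCl, DMAP (cat.), CH2Cl2, rt
Reagents that add atoms: 1,1,1,3,3,3-hexafluoropropan-2-ol, OC(C(F)(F)F)C(F)(F)F
Why: Steglich esterification gives an activated but isolable ester that tolerates organozinc chemistry and later serves as the acyl donor.

Step 11
Reactants: 15 1,1,1,3,3,3-hexafluoropropan-2-yl 3-methyl-4-[(triisopropylsilyl)oxy]benzoate
Product: 16 1,1,1,3,3,3-hexafluoropropan-2-yl 3-(bromomethyl)-4-[(triisopropylsilyl)oxy]benzoate
Conditions: NBS (1.05 equiv), AIBN (cat.), PhCF3, 85 °C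
Reagents that add atoms: N-bromosuccinimide, O=C1CCC(=O)N1Br
Why: Wohl–Ziegler radical bromination at the only benzylic C–H position.

Step 12
Reactants: 12 (5S,6S)-5-bromo-6-({(2S,3S)-3-[2-((2S)-3,3-dimethyloxiran-2-yl)ethyl]-3-methyloxiran-2-yl}methyl)-2,6-dimethylcyclohex-1-en-1-yl trifluoromethanesulfonate; 16 1,1,1,3,3,3-hexafluoropropan-2-yl 3-(bromomethyl)-4-[(triisopropylsilyl)oxy]benzoate
Product: 18 1,1,1,3,3,3-hexafluoropropan-2-yl 3-{[(5S,6S)-5-bromo-6-({(2S,3S)-3-[2-((2S)-3,3-dimethyloxiran-2-yl)ethyl]-3-methyloxiran-2-yl}methyl)-2,6-dimethylcyclohex-1-en-1-yl]methyl}-4-[(triisopropylsilyl)oxy]benzoate, via benzylic zinc bromide 17 (not isolated)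
Conditions: 16, Zn dust, LiCl, THF, 0 °C → rt; then 12, Pd(OAc)2 (5 mol %), SPhos (10 mol %), THF, rt
Reagents that add atoms: none
Why: Negishi coupling of a benzylic zinc reagent with the hindered enol triflate (a 2,6,6-trisubstituted cyclohexenyl triflate of the kind that cross-couples reliably) forms the C1–C2 bond and unmasks the tetrasubstituted ring alkene, the organozinc sparing the epoxides, the C–Br bond and the activated ester.

Step 13
Reactants: 18 1,1,1,3,3,3-hexafluoropropan-2-yl 3-{[(5S,6S)-5-bromo-6-({(2S,3S)-3-[2-((2S)-3,3-dimethyloxiran-2-yl)ethyl]-3-methyloxiran-2-yl}methyl)-2,6-dimethylcyclohex-1-en-1-yl]methyl}-4-[(triisopropylsilyl)oxy]benzoate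
Product: 21 O-triisopropylsilyl ether of the target, (6S,7S,9S,10S,13R), via dilithium bis(bromoalkoxide) 19 (not isolated), via 9-bromo-10-olate macrolactone 20 (not isolated)
Conditions: Li2NiBr4 (2.5 equiv), THF, 0 °C → rt; dilution to 1 mM, 40 °C; then K2CO3, MeOH, 0 °C
Reagents that add atoms: dilithium tetrabromonickelate(II), [Li+].[Li+].[Ni+2].[Br-].[Br-].[Br-].[Br-]
Why: Proposed new method: soft nucleophilic bromide opens both trisubstituted epoxides by SN2 at their secondary carbons (C9 and C13, inversion) and the metal-bound bromo-alkoxides persist instead of re-closing; only the C14 alkoxide can reach the activated hexafluoroisopropyl ester (15-membered transition state, against an 11-membered one for the C10 alkoxide), so it alone is acylated, and base then lets the C10 alkoxide displace the C9 bromide to restore the 9,10-epoxide with net retention while the C13 bromide, now next to an ester oxygen, stays as (R); the closest known reactions are the conversion of epoxides into bromohydrins with Li2NiBr4 and the onium-halide-catalysed insertion of oxiranes into active esters, neither of which has been run as a macrolactonization.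

Step 14
Reactants: 21 O-triisopropylsilyl ether of the target
Product: 22 target macrolactone, (6S,7S,9S,10S,13R)
Conditions: TBAF, AcOH (1:1), THF, 0 °C
Reagents that add atoms: none
Why: Buffered fluoride cleavage of the aryl silyl ether spares the epoxide, both secondary bromides and the tertiary benzoate, and avoids acid that could add the free phenol across the C2=C3 alkene.

Compound list
1 | 2-methylcyclohex-2-en-1-one | CC1=CCCCC1=O | starting material
2 | allenylboronic acid pinacol ester | C=C=CB1OC(C)(C)C(C)(C)O1 | starting material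
3 | (1S)-2-methyl-1-(prop-2-yn-1-yl)cyclohex-2-en-1-ol | C#CC[C@@]1(O)CCCC=C1C | intermediate
4 | (1S)-1-(but-2-yn-1-yl)-2-methylcyclohex-2-en-1-ol | CC#CC[C@@]1(O)CCCC=C1C | intermediate
5 | (2S,3S)-3-bromo-2-(but-2-yn-1-yl)-2-methylcyclohexan-1-one (Br trans to the butynyl group) | CC#CC[C@]1(C)[C@@H](Br)CCCC1=O | intermediate
6 | (2S,3S)-3-bromo-2-(but-2-yn-1-yl)-2,6-dimethylcyclohexan-1-one, both C6 epimers | CC#CC[C@]1(C)[C@@H](Br)CCC(C)C1=O | intermediate
7 | (5S,6S)-5-bromo-6-(but-2-yn-1-yl)-2,6-dimethylcyclohex-1-en-1-yl trifluoromethanesulfonate | CC#CC[C@]1(C)[C@@H](Br)CCC(C)=C1OS(=O)(=O)C(F)(F)F | intermediate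
8 | (5S,6S)-5-bromo-6-[(2E)-3-iodobut-2-en-1-yl]-2,6-dimethylcyclohex-1-en-1-yl trifluoromethanesulfonate | C/C(I)=C\C[C@]1(C)[C@@H](Br)CCC(C)=C1OS(=O)(=O)C(F)(F)F | intermediate
9 | 5-bromo-2-methylpent-2-ene | CC(C)=CCCBr | starting material
10 | (4-methylpent-3-en-1-yl)zinc bromide | CC(C)=CCC[Zn]Br | intermediate
11 | (5S,6S)-5-bromo-6-[(2E)-3,7-dimethylocta-2,6-dien-1-yl]-2,6-dimethylcyclohex-1-en-1-yl trifluoromethanesulfonate | CC(C)=CCC/C(C)=C/C[C@]1(C)[C@@H](Br)CCC(C)=C1OS(=O)(=O)C(F)(F)F | intermediate
12 | (5S,6S)-5-bromo-6-({(2S,3S)-3-[2-((2S)-3,3-dimethyloxiran-2-yl)ethyl]-3-methyloxiran-2-yl}methyl)-2,6-dimethylcyclohex-1-en-1-yl trifluoromethanesulfonate | CC1(C)O[C@H]1CC[C@]2(C)O[C@H]2C[C@]3(C)[C@@H](Br)CCC(C)=C3OS(=O)(=O)C(F)(F)F | intermediate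
13 | 4-hydroxy-3-methylbenzoic acid | Cc1cc(C(=O)O)ccc1O | starting material
14 | 3-methyl-4-[(triisopropylsilyl)oxy]benzoic acid | Cc1cc(C(=O)O)ccc1O[Si](C(C)C)(C(C)C)C(C)C | intermediate
15 | 1,1,1,3,3,3-hexafluoropropan-2-yl 3-methyl-4-[(triisopropylsilyl)oxy]benzoate | Cc1cc(C(=O)OC(C(F)(F)F)C(F)(F)F)ccc1O[Si](C(C)C)(C(C)C)C(C)C | intermediate
16 | 1,1,1,3,3,3-hexafluoropropan-2-yl 3-(bromomethyl)-4-[(triisopropylsilyl)oxy]benzoate | BrCc1cc(C(=O)OC(C(F)(F)F)C(F)(F)F)ccc1O[Si](C(C)C)(C(C)C)C(C)C | intermediate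
17 | benzylic zinc bromide derived from 16 | Br[Zn]Cc1cc(C(=O)OC(C(F)(F)F)C(F)(F)F)ccc1O[Si](C(C)C)(C(C)C)C(C)C | intermediate
18 | seco bis-epoxide: hexafluoroisopropyl 3-{[(5S,6S)-5-bromo-6-({(2S,3S)-3-[2-((2S)-3,3-dimethyloxiran-2-yl)ethyl]-3-methyloxiran-2-yl}methyl)-2,6-dimethylcyclohex-1-en-1-yl]methyl}-4-[(triisopropylsilyl)oxy]benzoate | CC1(C)O[C@H]1CC[C@]2(C)O[C@H]2C[C@]3(C)[C@@H](Br)CCC(C)=C3Cc4cc(C(=O)OC(C(F)(F)F)C(F)(F)F)ccc4O[Si](C(C)C)(C(C)C)C(C)C | intermediate
19 | dilithium (6S,7S,9R,10S,13R)-6,9,13-tribromo-10,14-diolate of the seco ester (both epoxides opened by bromide) | [Li+].[Li+].[O-]C(C)(C)[C@H](Br)CC[C@](C)([O-])[C@H](Br)C[C@]1(C)[C@@H](Br)CCC(C)=C1Cc2cc(C(=O)OC(C(F)(F)F)C(F)(F)F)ccc2O[Si](C(C)C)(C(C)C)C(C)C | intermediate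
20 | (6S,7S,9R,10S,13R)-9-bromo-10-hydroxy macrolactone, O-triisopropylsilyl ether (formed as its lithium alkoxide) | CC1=C2Cc3cc(ccc3O[Si](C(C)C)(C(C)C)C(C)C)C(=O)OC(C)(C)[C@H](Br)CC[C@](C)(O)[C@H](Br)C[C@]2(C)[C@@H](Br)CC1 | intermediate
21 | (6S,7S,9S,10S,13R)-macrolactone, O-triisopropylsilyl ether of the target | CC1=C2Cc3cc(ccc3O[Si](C(C)C)(C(C)C)C(C)C)C(=O)OC(C)(C)[C@H](Br)CC[C@]3(C)O[C@H]3C[C@]2(C)[C@@H](Br)CC1 | intermediate
22 | (6S,7S,9S,10S,13R)-6,13-dibromo-9,10-epoxy macrolactone of 4-hydroxybenzoic acid (CID46880797) | CC1=C2Cc3cc(ccc3O)C(=O)OC(C)(C)[C@H](Br)CC[C@]3(C)O[C@H]3C[C@]2(C)[C@@H](Br)CC1 | target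

Total step count: 14. Longest linear sequence: 11 steps (steps 1–8 and 12–14).

Steps most likely to fail

1. Step 13 (Proposed new method). Acyl transfer from the hindered, metal-bound C14 alkoxide may be slow at the dilution needed; the bis-epoxide could then re-form, or the C10 alkoxide could open the 13,14-epoxide in a 5-exo sense before bromide does. The fallback uses known reactions only, sets out from 18 and comes back at 21. The activated ester is cleaved with LiOH (1.1 equiv, THF–H2O, 0 °C) to the bis-epoxy acid F1. LiBr/AcOH in THF then opens both epoxides at C9 and C13 under protic, non-basic conditions to give the bis(bromohydrin) acid F2. Shiina macrolactonization (MNBA, DMAP, toluene, high dilution) should acylate the C14 hydroxyl, the C10 hydroxyl being out of reach, and give 20 as an isolated alcohol. K2CO3 in MeOH re-closes the 9,10-epoxide to 21.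

2. Step 3 (key step). The bromonium ion may be captured by the hydroxyl (bromo-epoxide), or the ring C2–C3 bond may migrate (ring contraction), in place of the 1,2-shift of C8. The fallback sets out from 1 and comes back at 5, replacing the rearrangement by desymmetrization of a prochiral dione. Pd(II)/t-BuOOH oxidation of enone 1 gives 2-methylcyclohexane-1,3-dione F3 (which is also commercial). C-alkylation with 1-bromobut-2-yne (aq. NaOH) gives 2-(but-2-yn-1-yl)-2-methylcyclohexane-1,3-dione F4. Enantioselective mono-reduction (ketoreductase, or a CBS catalyst with catecholborane) gives the (2R,3R)-hydroxy ketone F5, with the hydroxyl cis to the butynyl group. Triflation (Tf2O, 2,6-lutidine) gives the triflate F6, and LiBr displaces it with inversion to give 5. This SN2 step at a centre next to a quaternary carbon is the weak point of the fallback.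

3. Step 1. Facial discrimination at the α-branched cyclic enone may be poor, and any loss of enantiomeric purity is relayed to C6 and C7 by step 3. The fallback sets out from 1 and comes back at 3, setting the carbinol by substrate control. CBS reduction of 1 with (S)-Me-CBS/BH3 gives (R)-2-methylcyclohex-2-en-1-ol F7. VO(acac)2/t-BuOOH epoxidation syn to the hydroxyl gives the epoxy alcohol F8, and Dess–Martin oxidation gives the epoxy ketone F9. Propargylmagnesium bromide (THF, −78 °C) adds anti to the epoxide to give the epoxy carbinol F10. WCl6/n-BuLi deoxygenation of the epoxide returns the alkene and gives 3.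

Further compounds
F1 | step 13 | bis-epoxy seco acid, 3-{[(5S,6S)-5-bromo-6-({(2S,3S)-3-[2-((2S)-3,3-dimethyloxiran-2-yl)ethyl]-3-methyloxiran-2-yl}methyl)-2,6-dimethylcyclohex-1-en-1-yl]methyl}-4-[(triisopropylsilyl)oxy]benzoic acid | CC1(C)O[C@H]1CC[C@]2(C)O[C@H]2C[C@]3(C)[C@@H](Br)CCC(C)=C3Cc4cc(C(=O)O)ccc4O[Si](C(C)C)(C(C)C)C(C)C
F2 | step 13 | (6S,7S,9R,10S,13R)-6,9,13-tribromo-10,14-dihydroxy seco acid, O-triisopropylsilyl ether | OC(C)(C)[C@H](Br)CC[C@](C)(O)[C@H](Br)C[C@]1(C)[C@@H](Br)CCC(C)=C1Cc2cc(C(=O)O)ccc2O[Si](C(C)C)(C(C)C)C(C)C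
F3 | step 3 | 2-methylcyclohexane-1,3-dione | CC1C(=O)CCCC1=O
F4 | step 3 | 2-(but-2-yn-1-yl)-2-methylcyclohexane-1,3-dione | CC#CCC1(C)C(=O)CCCC1=O
F5 | step 3 | (2R,3R)-2-(but-2-yn-1-yl)-3-hydroxy-2-methylcyclohexan-1-one | CC#CC[C@]1(C)[C@H](O)CCCC1=O
F6 | step 3 | (1R,2R)-2-(but-2-yn-1-yl)-2-methyl-3-oxocyclohexyl trifluoromethanesulfonate | CC#CC[C@]1(C)[C@H](OS(=O)(=O)C(F)(F)F)CCCC1=O
F7 | step 1 | (1R)-2-methylcyclohex-2-en-1-ol | O[C@@H]1CCCC=C1C
F8 | step 1 | (1R,2R,6S)-1-methyl-7-oxabicyclo[4.1.0]heptan-2-ol (epoxide syn to the hydroxyl) | O[C@@H]1CCC[C@@H]2O[C@]12C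
F9 | step 1 | (1S,6S)-1-methyl-7-oxabicyclo[4.1.0]heptan-2-one | O=C1CCC[C@@H]2O[C@]12C
F10 | step 1 | (1S,2S,6S)-1-methyl-2-(prop-2-yn-1-yl)-7-oxabicyclo[4.1.0]heptan-2-ol | C#CC[C@@]1(O)CCC[C@@H]2O[C@]12C
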